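**Retrosynthetic overview**
1. Target 15 ⇐ tri-O-methyl acid 14 (cleave three aryl methyl ethers) ⇐ thioester 13 (thioester → acid).
2. 13 ⇐ enal 8 + alkyne 12 + MeOH: a carbene-catalysed homoenolate addition makes the C4–C(alkene) bond and sets C3, C4, the E alkene and the C3 methyl ester in one step.
3. 8 ⇐ 2,4,5-trimethoxybenzoic acid 5 + keto sulfoxonium ylide 4: carboxylate-directed C–H annulation closes the pyranone (lactone) ring, the only ring made; the benzene ring is bought.
4. 4 ⇐ methyl dimethoxyacetate 1 + trimethylsulfoxonium iodide 2; 12 ⇐ methyl propiolate 9 + S-ethyl chlorothioformate 10.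

Assumption: the SMILES is read as the (3S,4R)-trans lactone with an E (fumarate-type) alkene; the facial sense of the chiral carbene in step 4 is to be established on the first run, and both enantiomers of the precatalyst are equally available.

**Route**

Step 1
Reactants: 1 methyl 2,2-dimethoxyacetate; 2 trimethylsulfoxonium iodide
Product: 4 1-[dimethyl(oxo)-λ6-sulfanylidene]-3,3-dimethoxypropan-2-one, via dimethylsulfoxonium methylide 3 (not isolated)
Conditions: 2 (3.0 equiv), KOtBu (3.0 equiv), THF, reflux, 2 h; then 1, 0 °C → reflux, 2 h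
Reagents that add atoms: none
Why: Acylation of the Corey–Chaykovsky methylide by an ester gives the stabilised β-keto sulfoxonium ylide; no stereocentre is involved.

Step 2
Reactants: 5 2,4,5-trimethoxybenzoic acid; 4 1-[dimethyl(oxo)-λ6-sulfanylidene]-3,3-dimethoxypropan-2-one
Product: 8 5,6,8-trimethoxy-1-oxo-1H-isochromene-3-carbaldehyde, via keto acid 6 (not isolated), via dimethyl acetal 7 (not isolated)
Conditions: [Cp*RhCl2]2 (2.5 mol %), AgSbF6 (10 mol %), NaOAc (30 mol %), ClCH2CH2Cl, 80 °C; then 3 M aq HCl/THF, 50 °C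
Reagents that add atoms: water (O)
Why: Carboxylate-directed C–H acylmethylation/annulation of a benzoic acid with a sulfoxonium ylide under trivalent rhodium catalysis: rhodation at the only free ortho C–H, carbene transfer with loss of DMSO, cyclodehydration of keto acid 6 to isocoumarin 7, then acetal hydrolysis to the enal 8.

Step 3
Reactants: 9 methyl propiolate; 10 S-ethyl chlorothioformate
Product: 12 S-ethyl 4-methoxy-4-oxobut-2-ynethioate, via lithium acetylide 11 (not isolated)
Conditions: LiN(SiMe3)2 (1.05 equiv), THF, −78 °C, 20 min; then 10, −78 → −40 °C; AcOH quench at −78 °C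
Reagents that add atoms: none
Why: C-acylation of a lithium acetylide by a chlorothioformate gives the mixed ester/thioester alkyne, whose two acyl groups differ enough in acceptor strength to direct the next step; no stereocentre is involved.

Step 4
Reactants: 8 5,6,8-trimethoxy-1-oxo-1H-isochromene-3-carbaldehyde; 12 S-ethyl 4-methoxy-4-oxobut-2-ynethioate
Product: 13 methyl (3S,4R)-4-[(2E)-4-(ethylsulfanyl)-1-methoxy-1,4-dioxobut-2-en-2-yl]-5,6,8-trimethoxy-1-oxo-3,4-dihydro-1H-isochromene-3-carboxylate
Conditions: cis-5a,10b-dihydro-2-(2,4,6-trimethylphenyl)-4H,6H-indeno[2,1-b][1,2,4]triazolo[4,3-d][1,4]oxazinium chloride (10 mol %; enantiomer chosen for the configuration of 13), i-Pr2NEt (20 mol %), MeOH (5 equiv), 12 (2.0 equiv, syringe pump over 6 h), THF, 4 Å MS, 0 → 23 °C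
Reagents that add atoms: methanol (CO)
Why: Proposed new method: the triazolylidene adds to the aldehyde of 8 and the extended Breslow intermediate acts as a homoenolate, nucleophilic at C4 (the enal β-carbon, normally electrophilic), which attacks the alkyne carbon of 12 that carries CO2Me and lies β to the more activating thioester (also normally electrophilic); the chiral N-mesityl aminoindanol carbene shields one face to set C4 as R, the allenolate is protonated anti to the bulky new substituent to give the E alkene, the enol azolium is protonated at C3 and the C3-labile acyl azolium settles in the trans-diaxial (3S,4R) arrangement before methanolysis gives the C3 methyl ester and frees the catalyst; the ring oxygen on C3 sits on an sp2 carbon in the nodal plane of the Breslow π-system, so redox elimination is not expected; the closest known reaction type is the NHC-catalysed homoenolate conjugate addition/redox esterification of enals with chalcones or nitroalkenes in alcohols.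

Step 5
Reactants: 13 methyl (3S,4R)-4-[(2E)-4-(ethylsulfanyl)-1-methoxy-1,4-dioxobut-2-en-2-yl]-5,6,8-trimethoxy-1-oxo-3,4-dihydro-1H-isochromene-3-carboxylate
Product: 14 (2E)-4-methoxy-4-oxo-3-[(3S,4R)-5,6,8-trimethoxy-3-(methoxycarbonyl)-1-oxo-3,4-dihydro-1H-isochromen-4-yl]but-2-enoic acid
Conditions: AgO2CCF3 (2.5 equiv), THF/H2O 4:1, 23 °C, dark, argon
Reagents that add atoms: water (O)
Why: Thiophilic activation of the thioester by monovalent silver lets water cleave it selectively while the two methyl esters and the lactone are untouched, and the neutral-to-acidic medium leaves C3, C4 and the alkene unchanged (silver-assisted thioester hydrolysis).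

Step 6
Reactants: 14 (2E)-4-methoxy-4-oxo-3-[(3S,4R)-5,6,8-trimethoxy-3-(methoxycarbonyl)-1-oxo-3,4-dihydro-1H-isochromen-4-yl]but-2-enoic acid
Product: 15 (2E)-4-methoxy-4-oxo-3-[(3S,4R)-5,6,8-trihydroxy-3-(methoxycarbonyl)-1-oxo-3,4-dihydro-1H-isochromen-4-yl]but-2-enoic acid
Conditions: BBr3 (8 equiv), CH2Cl2, −78 → 0 °C; then ice-water, argon
Reagents that add atoms: none
Why: Lewis-acid ether cleavage by BBr3 removes aryl methyl ethers (the C8 ether chelation-assisted, the C5/C6 pair as a catechol diether) at low temperature, faster than alkyl methyl ester cleavage, and the non-enolising acidic conditions leave both stereocentres and the E alkene intact.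

**Compound list**
1 | methyl 2,2-dimethoxyacetate | COC(OC)C(=O)OC | starting material
2 | trimethylsulfoxonium iodide | C[S+](C)(C)=O.[I-] | starting material
3 | dimethylsulfoxonium methylide | C=S(C)(C)=O | intermediate
4 | 1-[dimethyl(oxo)-λ6-sulfanylidene]-3,3-dimethoxypropan-2-one | COC(OC)C(=O)C=S(C)(C)=O | intermediate
5 | 2,4,5-trimethoxybenzoic acid | COc1cc(OC)c(OC)cc1C(=O)O | starting material
6 | 2-(3,3-dimethoxy-2-oxopropyl)-3,4,6-trimethoxybenzoic acid | COC(OC)C(=O)Cc1c(OC)c(OC)cc(OC)c1C(=O)O | intermediate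
7 | 3-(dimethoxymethyl)-5,6,8-trimethoxy-1H-isochromen-1-one | COC(OC)c1cc2c(OC)c(OC)cc(OC)c2c(=O)o1 | intermediate
8 | 5,6,8-trimethoxy-1-oxo-1H-isochromene-3-carbaldehyde | O=Cc1cc2c(OC)c(OC)cc(OC)c2c(=O)o1 | intermediate
9 | methyl propiolate | COC(=O)C#C | starting material
10 | S-ethyl chlorothioformate | CCSC(Cl)=O | starting material
11 | methyl 3-lithiopropiolate | COC(=O)C#C[Li] | intermediate
12 | S-ethyl 4-methoxy-4-oxobut-2-ynethioate | CCSC(=O)C#CC(=O)OC | intermediate
13 | methyl (3S,4R)-4-[(2E)-4-(ethylsulfanyl)-1-methoxy-1,4-dioxobut-2-en-2-yl]-5,6,8-trimethoxy-1-oxo-3,4-dihydro-1H-isochromene-3-carboxylate | COC(=O)/C(=C/C(=O)SCC)[C@H]1c2c(OC)c(OC)cc(OC)c2C(=O)O[C@@H]1C(=O)OC | intermediate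
14 | (2E)-4-methoxy-4-oxo-3-[(3S,4R)-5,6,8-trimethoxy-3-(methoxycarbonyl)-1-oxo-3,4-dihydro-1H-isochromen-4-yl]but-2-enoic acid | COC(=O)/C(=C/C(=O)O)[C@H]1c2c(OC)c(OC)cc(OC)c2C(=O)O[C@@H]1C(=O)OC | intermediate
15 | (2E)-4-methoxy-4-oxo-3-[(3S,4R)-5,6,8-trihydroxy-3-(methoxycarbonyl)-1-oxo-3,4-dihydro-1H-isochromen-4-yl]but-2-enoic acid | COC(=O)/C(=C/C(=O)O)[C@H]1c2c(O)c(O)cc(O)c2C(=O)O[C@@H]1C(=O)OC | target

**Step count**
Total: 6 steps. Longest linear sequence: 5 steps (1 → 2 → 4 → 5 → 6); step 3 is a one-step side branch.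

**Steps most likely to fail**

Step 4. This is the least precedented step. The α-acyloxy enal class is untested in homoenolate chemistry; the free carbene or methanol can add irreversibly to the alkyne (hence slow addition and excess 12); β-protonation of the homoenolate competes; and ee and the cis/trans ratio at C3 are not assured. Base must stay weak, because a C4 carbanion in 13 would open the lactone by β-elimination. The fallback sets out from 8 and comes back at 13, using normal-polarity bond formation and a reduction to set the stereocentres. Oxidative esterification of 8 (1,3-dimesitylimidazolium chloride, DBU, MnO2, MeOH) gives methyl 5,6,8-trimethoxy-1-oxo-1H-isochromene-3-carboxylate F1. NaOMe in MeOH opens the enol lactone to the aryl pyruvate methyl 3,4,6-trimethoxy-2-(3-methoxy-2,3-dioxopropyl)benzoate F2. Its enol adds as an ordinary Michael donor (Et3N cat., CH2Cl2) to alkyne 12, again β to the thioester, to give racemic methyl 2-[(4E)-6-(ethylsulfanyl)-1-methoxy-4-(methoxycarbonyl)-1,2,6-trioxohex-4-en-3-yl]-3,4,6-trimethoxybenzoate F3, which is configurationally labile at the benzylic carbon. Dynamic kinetic asymmetric transfer hydrogenation of the α-keto ester (RuCl(p-cymene)(TsDPEN) as the enantiomer that delivers F4, HCO2H/Et3N) sets both centres and gives methyl 2-[(2S,3R,4E)-6-(ethylsulfanyl)-2-hydroxy-1-methoxy-4-(methoxycarbonyl)-1,6-dioxohex-4-en-3-yl]-3,4,6-trimethoxybenzoate F4. F4 lactonises onto the aryl ester (TsOH cat., toluene) to return 13.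

Step 6. BBr3 may also cleave a methyl ester, let the C5 phenol lactonise onto the neighbouring ester, or isomerise the alkene through HBr; the product is an air-sensitive hydroquinone. The fallback sets out from 14 and comes back at 15 without any Lewis acid. (NH4)2Ce(NO3)6 in MeCN/H2O at 0 °C oxidises the para-related C5/C8 methoxy pair to the quinone (2E)-4-methoxy-3-[(3S,4R)-6-methoxy-3-(methoxycarbonyl)-1,5,8-trioxo-3,4,5,8-tetrahydro-1H-isochromen-4-yl]-4-oxobut-2-enoic acid F5. Dilute aqueous H2SO4 in dioxane hydrolyses the vinylogous ester at C6 to (2E)-3-[(3S,4R)-6-hydroxy-3-(methoxycarbonyl)-1,5,8-trioxo-3,4,5,8-tetrahydro-1H-isochromen-4-yl]-4-methoxy-4-oxobut-2-enoic acid F6. Na2S2O4 in water/EtOAc reduces the quinone to 15.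

Step 2. The C–H bond to be activated is flanked by the carboxylate and a methoxy group, and the acetal-bearing ylide may not survive the Lewis-acidic medium. The fallback sets out from 5 and comes back at 8 by halogenation and alkyne coupling instead of carbene transfer. Carboxylate-directed ortho-iodination (Pd(OAc)2 cat., PhI(OAc)2, I2, DMF) gives 2-iodo-3,4,6-trimethoxybenzoic acid F7. Coupling–cyclisation with 3,3-diethoxyprop-1-yne (Pd(PPh3)4, ZnCl2, Et3N, DMF, 100 °C) gives 3-(diethoxymethyl)-5,6,8-trimethoxy-1H-isochromen-1-one F8. Aqueous HCl/THF then gives 8.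

**Further compounds**
F1 | step 4 | methyl 5,6,8-trimethoxy-1-oxo-1H-isochromene-3-carboxylate | COC(=O)c1cc2c(OC)c(OC)cc(OC)c2c(=O)o1
F2 | step 4 | methyl 3,4,6-trimethoxy-2-(3-methoxy-2,3-dioxopropyl)benzoate | COC(=O)C(=O)Cc1c(OC)c(OC)cc(OC)c1C(=O)OC
F3 | step 4 | racemic methyl 2-[(4E)-6-(ethylsulfanyl)-1-methoxy-4-(methoxycarbonyl)-1,2,6-trioxohex-4-en-3-yl]-3,4,6-trimethoxybenzoate | COC(=O)/C(=C/C(=O)SCC)C(C(=O)C(=O)OC)c1c(OC)c(OC)cc(OC)c1C(=O)OC
F4 | step 4 | methyl 2-[(2S,3R,4E)-6-(ethylsulfanyl)-2-hydroxy-1-methoxy-4-(methoxycarbonyl)-1,6-dioxohex-4-en-3-yl]-3,4,6-trimethoxybenzoate | COC(=O)/C(=C/C(=O)SCC)[C@H]([C@H](O)C(=O)OC)c1c(OC)c(OC)cc(OC)c1C(=O)OC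
F5 | step 6 | (2E)-4-methoxy-3-[(3S,4R)-6-methoxy-3-(methoxycarbonyl)-1,5,8-trioxo-3,4,5,8-tetrahydro-1H-isochromen-4-yl]-4-oxobut-2-enoic acid | COC(=O)/C(=C/C(=O)O)[C@H]1C2=C(C(=O)O[C@@H]1C(=O)OC)C(=O)C=C(OC)C2=O
F6 | step 6 | (2E)-3-[(3S,4R)-6-hydroxy-3-(methoxycarbonyl)-1,5,8-trioxo-3,4,5,8-tetrahydro-1H-isochromen-4-yl]-4-methoxy-4-oxobut-2-enoic acid | COC(=O)/C(=C/C(=O)O)[C@H]1C2=C(C(=O)O[C@@H]1C(=O)OC)C(=O)C=C(O)C2=O
F7 | step 2 | 2-iodo-3,4,6-trimethoxybenzoic acid | OC(=O)c1c(I)c(OC)c(OC)cc1OC
F8 | step 2 | 3-(diethoxymethyl)-5,6,8-trimethoxy-1H-isochromen-1-one | CCOC(OCC)c1cc2c(OC)c(OC)cc(OC)c2c(=O)o1
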